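The vessel was stirred, at constant volume and temperature, and its four flasks differed in how the substrate or the activator went in.

all flasks: capture agent 1.00 mM; time 5.0 min
- teal: substrate 20 mM; activator 22.0 mM; everything together at the start
- grey: substrate 20 mM (in portions, 5, over 4.0 min); activator 22.0 mM; first portion at the start, last at 4.0 min
- ochre: substrate 20 mM; activator 22.0 mM (fed, over 4.0 min); all else is in the flask from the start; the feed brings no volume worth counting
- violet: substrate 20 mM (fed, over 4.0 min); activator 22.0 mM; all else is in the flask from the start; the feed brings no volume worth counting

1. the flask that comes out highest in amount of ring, in percent of the substrate charged, or "all alike" when all lie within 1.5 percentage points (teal / grey / ochre / violet / all alike)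
2. ring at the end, in percent of the substrate charged, teal
3. ring at the end, in percent of the substrate charged, grey
4. ring at the end, in percent of the substrate charged, ochre
5. ring at the end, in percent of the substrate charged, violet

- in percentages every species weighs as the substrate in it: one open dimer counts as two
- run time (teal): 5.0 min

Substrate and activator give the activated form, with constant 0.57 M⁻¹ s⁻¹. That form closes to ring at 0.11 s⁻¹ or decays to side product at 0.0082 s⁻¹. The ring passes to its isomer and back, with constant 6.4, so the quantity I carried was the ring share, the fraction of the ring-plus-isomer pool that stands as ring at equilibrium, 13.5%. Taking 0.10 s⁻¹ as the forward constant, the pool relaxes with a lifetime of 8.65 s, and the run lasts 34.7 such lifetimes, so [ring] follows its pool.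

But the whole charge does not reach the pool in that time. Substrate is the limiting reagent, charged at 20 mM against 22.0 mM. Treating the two charges as equal in a second-order step, I had teal keep 22.6% of its substrate. Closure takes 93.1% of what reacts, so teal's pool came to 72.0% and its ring to 9.72%.

Was the open dimer a hole in this? Even at the full charge of substrate, that step drains the activated form at 0.0100 s⁻¹, slower than the 0.118 s⁻¹ of the other two, so I dropped it. Capture, at 2.600 × 10⁻⁴ s⁻¹, is slower still.

A harder doubt was that following is not sitting on the share: while the pool grows, ring runs ahead by the feed rate times the lifetime times the isomer's fraction. For teal's last moments this added 0.45 percentage points, which gave 10.2%.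

In the slow flasks a reagent arrives 2.00 min late on average. The step needs both partners, so I gave them one reaction time of 3.00 min. They keep 32.8%, their pool is 62.6%, and their lead came to 0.94 points, larger than teal's. That made grey 9.39%, ochre 9.39% and violet 9.39%. This single delay is crude, but the smaller pool and the larger lead pull against each other, and the gap of 0.79 points stayed smaller than the margin of 1.5 points, so I committed to all alike.

The forecast said all alike, with 9.8% for teal, 9.3% for grey, 8.9% for ochre and 9.3% for violet, holding that “capture and dimer losses barely matter”; it differs from my reckoning in parting the slow flasks.

The simulation gave all alike, with 9.97% for teal, 9.21% for grey, 9.00% for ochre and 9.28% for violet.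

    substrate + activator → activated form (k1 = 0.57 M⁻¹ s⁻¹)
    activated form → ring (k2 = 0.11 s⁻¹)
    substrate + activated form → open dimer (k3 = 0.50 M⁻¹ s⁻¹)
    capture agent + activated form → trapped intermediate (k4 = 0.26 M⁻¹ s⁻¹)
    activated form → side product (k5 = 0.0082 s⁻¹)
    ring ⇌ isomer of the product (K6 = 6.4, k6 = 0.10 s⁻¹)

With the step between ring and isomer struck out, both ways, ochre ends with 58.3% of ring instead of 9.00%, so that equilibrium is the main reason for the low figure. The struck-out figure stands for ochre's pool, and the ring share of it gives 7.88%, the remainder being the lead of a flask still forming. The neighbour of ochre charged with 50 mM of substrate held 27.2% of isomer and 4.78% of ring, where the ring share of their sum gives 4.32%.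

(The numbers of this flask belong to no real substance.)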